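## Structural features

The target is a flavonol: benzene ring A is fused to the 4-pyranone ring C (a 4H-chromen-4-one), and the 4-hydroxyphenyl ring B is joined to C2 of ring C by a single C–C bond. Ring C carries the enolic 3-OH beside the C4 carbonyl. Ring A carries oxygen on C5, C7 and C8a (the ring oxygen O1), the 1,3,5-pattern of phloroglucinol, and the acyl carbon C4 on C4a. There is no stereocentre, so nothing has to be set or relayed; the only stereochemical element met on the way is the geometry of an enol ether double bond, which vanishes on ring closure. The fragile group is the aryl sulfate monoester on O7: it withstands base and hydrogenolysis but is hydrolysed by acid, and as the free acid by itself, so it must arrive late and be followed only by neutral or reductive operations. The real difficulty is differentiation of oxygen: exactly one of four hydroxyl-type oxygens (O7) is sulfated, and the three ring A oxygens all end up different (O1 in the ring, O5 free and hydrogen-bonded to C4=O, O7 sulfated) although they stem from a symmetrical arene. The key step exploits the fact that C4a and C8a are neighbours on ring A bearing the acyl carbon C4 and the oxygen O1, with the C5 oxygen flanking C4a. This ortho acyl/oxygen pair beside an alkoxy group is what results when a 3-alkoxyaryne is inserted into the C–O bond of a carboxylic acid.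

## Logic of the disconnections

20 from 18 (through 19). The bonds traced back are the two benzyl C–O bonds on O3 and O4' and the sulfate O–H (held as its sodium salt). They go first because the sulfate, once present, tolerates only neutral or reductive chemistry, and hydrogenolysis is the deprotection that meets this. The gain is a precursor, 18, that is a stable salt with every other oxygen masked or inert. The forward step must cleave two benzyl ethers without reducing C2=C3 or the S–O bond, and the acid form must be set free with one equivalent of acid in the cold.

18 from 17. The O7–S bond is cut. In 17 only O5–H and O7–H are free, and O5–H is tied up in a hydrogen bond to the C4 carbonyl, so the two need no separate protecting groups. The gain is that ring A of all earlier compounds may carry two identical protecting groups and can come from a symmetrical arene. The forward step must sulfate one of two free phenols, which calls for a mild sulfur trioxide–amine complex.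

17 from 15 (through 16). The two acetal C–O bonds on O5 and O7 are restored and then O1–C2 is cut. O1–C2 is a vinylogous ester bond, the natural outcome of a phenoxide addition–elimination; opening it turns the bicyclic core into an aryl ketone whose ring A and side chain meet at C4 alone. The demands are a leaving group on C2 (methoxide), a free O1–H ortho to the ketone, and ring A protecting groups that survive base yet leave in acid without loss of benzyl ethers.

15 from 8 and 13 (through 14). The bonds C4–C4a and O1–C8a are cut together. Here the ortho acyl/oxygen pattern with the C5 oxygen beside C4a is read as an insertion retron: O1 and C4 both come from the carboxyl group of 13, and ring A comes from 14, released from 8. The gain is the largest of the plan: a ketone with a tetrasubstituted arene and three distinct ring A oxygens falls into two fragments of similar size, one derived from a symmetrical triol. The forward step must add the carboxylate oxygen to the carbon of 14 remote from the flanking acetal, must transfer the acyl group to carbon faster than the aryl anion is protonated, and must leave the enol ether double bond of 13 alone.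

8 from 1 (through 7, 6, 5, 4, 3 and 2). In turn the triflate O–S bond, the ring C–Si bond, the carbamate O–C(=O) bond and the two acetal O–CH2 bonds are cut; the carbamate is a temporary group present in 3 to 6 only. The reason is that the oxygen that will become the leaving group can first serve, as its carbamate, to direct metalation and silylation to its own ortho position. The gain is a return to 1, in which all ring positions are equivalent. The demands are lithiation at the carbon between the carbamate and an acetal, not between the two acetals, and acceptance of a statistical partial etherification of 1.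

13 from 9 and 10 (through 12 and 11). The acid is traced to its ethyl ester, the enol O–CH3 bond is cut, and then the C2–C3 bond (flavone numbering). An enol ether of this kind is the O-alkylated enolate of a β-keto ester, and the β-keto ester is the retron of a crossed Claisen acylation. The gain is two commercial pieces, each with its benzyl ether in place, so that O3 and O4' need no later protection. The demands are acylation on carbon, methylation on oxygen, and isolation of 13 without strong acid.

## Other disconnections considered

Alternative 1: The cut is the single bond O1–C8a. In the forward direction the bromoaryl 1,3-diketone A2 would be enolised by K2CO3, and its enolate oxygen on C2 joined to C8a by an intramolecular Ullmann-type O-arylation with CuI and 1,10-phenanthroline. This closes ring C and gives 7-O-allyl-3,5,4'-tri-O-benzylkaempferol A1.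
- In its favour: the position of bromine fixes the regiochemistry without reliance on polarisation of a reactive intermediate.
- Better than the chosen plan: ring C is closed in the key step itself, where the chosen plan needs a separate closure.
- Better than the chosen plan: O7 alone carries an allyl group, so the sulfation site would be defined by a protecting group and not by the different reactivity of two free phenols.
- Against it here: A2 needs ring A with four different substituents in fixed positions (bromine, acyl, benzyloxy, allyloxy). These must be carved out of a symmetrical arene by stepwise, partly statistical desymmetrisation and an acylation ortho to bromine.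
- Against it here: the key step forms one bond and is not a fragment union. An alkoxy-substituted 1,3-diketone under carbonate at the temperature of a copper coupling may also suffer retro-Claisen cleavage or protodebromination.
- Comparison: on structure, both plans reach a 3,4'-dibenzylated flavonol core. On mechanism, oxidative addition and reductive elimination at monovalent copper replace a metal-free aryne addition. On step economy, the end-game from A1 (deallylation with zerovalent palladium, sulfation, hydrogenolysis) equals steps 9–11 in length, but the way to A2 is expected to be longer than the four steps to 8.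

Alternative 2: The cuts are C3–C4 and C2–C3, so that C3 with its oxygen is a one-carbon linchpin. (Benzyloxymethylene)triphenylphosphorane A5 would be C-acylated by the acid chloride A4. In the same flask the ylide carbon would then olefinate the neighbouring aryl ester carbonyl in an intramolecular Wittig reaction, giving 3,5,4'-tri-O-benzyl-7-O-(triisopropylsilyl)kaempferol A3.
- Better than the chosen plan: two C–C bonds and ring C are formed in one operation.
- In its favour: C3 arrives at the right oxidation level with its benzyl ether, and the ring A regiochemistry is entirely preset.
- Better than the chosen plan: the silyl ether on O7 is orthogonal to the benzyl ether on O5, so the sulfation site is unambiguous.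
- Against it here: A4 is a 2,4,6-trioxygenated benzoyl chloride with three different oxygen substituents. Its parent acid decarboxylates easily and must be desymmetrised, and an ortho-aroyloxy acid chloride is prone to acyl transfer.
- Against it here: A5 is a non-stabilised, strongly basic ylide of which a second equivalent is consumed by proton transfer, and it may attack the aryl ester or the aryl silyl ether. Olefination of an ester carbonyl by a stabilised ylide needs heat, and triphenylphosphine oxide is a stoichiometric burden.
- Comparison: on structure, A3 matches 16 in ring count. On mechanism, polar acylation and olefination replace the aryne. On step economy, the key step does more, but the supply of A4 is expected to cost clearly more steps than 8 and 13 together, so the total is not shorter.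

Alternative 3: The cuts are C8–C8a, C7–C8, C5–C6 and C4a–C5: all of ring A is built onto a preformed ring C. Irradiation of the diazo ketone A7 would cause loss of N2 and Wolff rearrangement, followed by [2+2] addition of (triisopropylsiloxy)acetylene A8. On warming, a four-electron ring opening, a six-electron ring closure and tautomerisation would give 3,4'-di-O-benzyl-7-O-(triisopropylsilyl)kaempferol A6 with the 5-OH free.
- Better than the chosen plan: this is the most bond-forming of all the plans (four C–C bonds and one ring).
- Better than the chosen plan: it is the only plan in which the free 5-OH and a uniquely masked O7 come directly out of the ring-forming step, with regiochemistry set by the polarity of the ynol ether and no desymmetrisation of a phloroglucinol.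
- Equal to the chosen plan: the end-game (desilylation, sulfation, hydrogenolysis) has three steps.
- Against it here: A7 requires a 2-aryl-3-benzyloxy-4-pyranone carboxylic acid and diazo chemistry, which is hazardous and several steps long, and A8 is a moisture-sensitive reagent made with strong base.
- Against it here: the 4-pyranone chromophore has photochemistry of its own that may compete with the Wolff rearrangement. The six-electron closure must also engage the pyranone C=C and interrupt its conjugation, and photochemical steps scale poorly.
- Comparison: on structure, A6 is the most advanced product of any key step. On mechanism, a pericyclic cascade replaces an ionic insertion. On safety and on the number of steps to the key precursors, the chosen plan is better.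

Key step: step 8

Remark: the target is drawn as the free hydrogen sulfate; such compounds are handled as salts, so the route carries the sodium salt and sets the acid form free with one equivalent of HCl at the very end.

Remark: the enol ether in 12, 13 and 15 is drawn as the Z isomer (MeO and BnO cis); this geometry is not carried into the target, so a mixture of geometrical isomers would serve equally.

## Route

Step 1
Reactants: 1 phloroglucinol
Product: 2 3,5-bis(methoxymethoxy)phenol
Conditions: CH2(OMe)2 (2.1 equiv), AcCl (2.1 equiv), ZnBr2 (cat.), toluene, rt; then 1, iPr2NEt, THF, 0 °C → rt; aq NH4Cl quench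
Reagents that add atoms: chloromethyl methyl ether, COCCl (made in the flask from dimethoxymethane, COCOC, and acetyl chloride, CC(=O)Cl)
Why: Williamson-type O-alkylation of phenols by methoxymethyl chloride generated in solution by ZnBr2-catalysed exchange, which avoids handling the neat carcinogenic reagent; the three hydroxyls of 1 are equivalent, so the outcome is statistical and 2 should be separable from mono- and tris-ether by chromatography, with the mono-ether resubmitted.

Step 2
Reactants: 2 3,5-bis(methoxymethoxy)phenol
Product: 3 3,5-bis(methoxymethoxy)phenyl N-(propan-2-yl)carbamate
Conditions: iPrNCO, Et3N (cat.), CH2Cl2, rt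
Reagents that add atoms: isopropyl isocyanate, CC(C)N=C=O
Why: Base-catalysed addition of the phenol to the isocyanate gives the secondary O-aryl carbamate, chosen because it is a strong director of ortho-metalation once N-silylated and can later be removed by amines under mild conditions.

Step 3
Reactants: 3 3,5-bis(methoxymethoxy)phenyl N-(propan-2-yl)carbamate
Product: 6 3,5-bis(methoxymethoxy)-2-(trimethylsilyl)phenyl N-(propan-2-yl)carbamate, via N-silyl carbamate 4 (not isolated), via N-silyl C-silyl carbamate 5 (not isolated)
Conditions: TBSOTf, TMEDA, Et2O, 0 °C → rt; then n-BuLi (2 equiv), TMEDA, −78 °C; TMSCl, −78 °C → rt; aq NaHSO4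
Reagents that add atoms: chlorotrimethylsilane, C[Si](C)(C)Cl; tert-butyldimethylsilyl trifluoromethanesulfonate, CC(C)(C)[Si](C)(C)OS(=O)(=O)C(F)(F)F (its silyl group is present in 4 and 5 only)
Why: Directed ortho-metalation: transient N-silylation masks the N–H, the O-carbamate (the stronger director) then steers lithiation to the doubly activated carbon it shares with one acetal and not to the carbon between the two acetals, TMSCl traps the aryllithium, and the acidic work-up removes the N-silyl group.

Step 4
Reactants: 6 3,5-bis(methoxymethoxy)-2-(trimethylsilyl)phenyl N-(propan-2-yl)carbamate
Product: 8 3,5-bis(methoxymethoxy)-2-(trimethylsilyl)phenyl trifluoromethanesulfonate, via 2-silyl phenol 7 (not isolated)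
Conditions: Et2NH, DBU, MeCN, 40 °C; then PhNTf2, rt
Reagents that add atoms: N-phenylbis(trifluoromethanesulfonimide), O=S(=O)(N(c1ccccc1)S(=O)(=O)C(F)(F)F)C(F)(F)F
Why: E1cB cleavage of the secondary carbamate (DBU removes the N–H proton, the phenoxide leaves, Et2NH scavenges the isocyanate as a urea) followed by O-triflation of the phenoxide in the same flask; the aryl–silicon bond and the acetals are inert to these bases.

Step 5
Reactants: 9 ethyl 2-(benzyloxy)acetate; 10 4-(benzyloxy)benzoyl chloride
Product: 11 ethyl 2-(benzyloxy)-3-[4-(benzyloxy)phenyl]-3-oxopropanoate (racemic)
Conditions: LiN(SiMe3)2 (2.1 equiv), THF, −78 °C; then 10, −78 → 0 °C; aq NH4Cl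
Reagents that add atoms: none
Why: Crossed Claisen-type C-acylation of the lithium enolate of the glycolate ester by the aroyl chloride; the second equivalent of base deprotonates the more acidic β-keto ester as it forms so that it cannot quench unreacted enolate, and the racemic centre of 11 is of no consequence because it becomes sp2 in step 6.

Step 6
Reactants: 11 ethyl 2-(benzyloxy)-3-[4-(benzyloxy)phenyl]-3-oxopropanoate
Product: 12 ethyl (Z)-2-(benzyloxy)-3-[4-(benzyloxy)phenyl]-3-methoxyprop-2-enoate
Conditions: Cs2CO3, MeOTs, DMF, rt → 40 °C
Reagents that add atoms: methyl p-toluenesulfonate, COS(=O)(=O)c1ccc(C)cc1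
Why: O-Alkylation of an ambident β-keto ester enolate: a cesium counter-ion in a dipolar aprotic solvent and a hard sulfonate electrophile favour reaction at oxygen, while C-methylation would have to build a fully substituted carbon; the non-volatile tosylate replaces diazomethane or dimethyl sulfate, and the Z isomer is expected from the non-chelated enolate although either isomer is usable.

Step 7
Reactants: 12 ethyl (Z)-2-(benzyloxy)-3-[4-(benzyloxy)phenyl]-3-methoxyprop-2-enoate
Product: 13 (Z)-2-(benzyloxy)-3-[4-(benzyloxy)phenyl]-3-methoxyprop-2-enoic acid
Conditions: LiOH, THF–MeOH–H2O, 40 °C; then 1 M HCl to pH 4, 0 °C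
Reagents that add atoms: water, O (delivered as lithium hydroxide, [Li+].[OH-])
Why: Ester saponification (acyl–oxygen cleavage by hydroxide); the enol ether is stable to base, and acidification is stopped near pH 4 in the cold so that the β-methoxy acrylic acid is not hydrolysed to a β-keto acid and decarboxylated.

Step 8
Reactants: 8 3,5-bis(methoxymethoxy)-2-(trimethylsilyl)phenyl trifluoromethanesulfonate; 13 (Z)-2-(benzyloxy)-3-[4-(benzyloxy)phenyl]-3-methoxyprop-2-enoic acid
Product: 15 (Z)-2-(benzyloxy)-3-[4-(benzyloxy)phenyl]-1-[2-hydroxy-4,6-bis(methoxymethoxy)phenyl]-3-methoxyprop-2-en-1-one, via 3,5-bis(methoxymethoxy)benzyne 14 (not isolated)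
Conditions: CsF (4 equiv), THF, sealed tube, 110–125 °C, 8 (1.5 equiv) added in portions; aq NH4Cl
Reagents that add atoms: none
Why: Fluoride attacks silicon in 8 and loss of triflate releases aryne 14, while excess CsF turns 13 into its cesium carboxylate and holds the HF formed as a sparingly soluble hydrogen difluoride. The carboxylate oxygen adds to the aryne carbon remote from the flanking acetal (the future C8a), because the inductively withdrawing C5 oxygen distorts the aryne and stabilises negative charge on the neighbouring carbon (the future C4a); the second acetal, meta to the site of attack, is too remote to override this. The aryl anion, held ortho to the acyloxy group, attacks the ester carbonyl in a 4-exo-trig manner and the benzo-fused four-membered alkoxide opens by C–O cleavage to the phenoxide of the ortho-hydroxyaryl ketone, an anionic Fries-type 1,3 shift of acyl from O to C that forms C4–C4a after O1–C8a. The closest known reaction type is the fluoride-induced insertion of arynes into the C–O bond of carboxylic acids to give ortho-hydroxyaryl ketones, which is favoured over simple O-arylation by an ethereal solvent and high temperature. No ring remains closed and no stereocentre is formed, and the enol ether geometry is carried through unchanged. The selectivities needed are the regiochemistry of addition (secured by the 3-alkoxy group of 14), acyl transfer over proton quench (secured by the scarcity of soluble proton donors in THF with excess CsF), and carboxylate addition over [2+2] cycloaddition to the enol ether (secured by the tetrasubstituted, carboxylate-conjugated and therefore hindered and less electron-rich double bond). Portionwise addition of 8 keeps the aryne concentration low so that the product phenoxide is not arylated; the push–pull enone is a weak acceptor, so ring closure is left to step 9, and any 16 that forms early is the intermediate of that step anyway.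

Step 9
Reactants: 15 (Z)-2-(benzyloxy)-3-[4-(benzyloxy)phenyl]-1-[2-hydroxy-4,6-bis(methoxymethoxy)phenyl]-3-methoxyprop-2-en-1-one
Product: 17 3,4'-di-O-benzylkaempferol, via bis(methoxymethyl) flavone 16 (not isolated)
Conditions: K2CO3, MeOH–THF, 50 °C; then 3 M HCl (to pH <1), 55 °C
Reagents that add atoms: none
Why: Intramolecular oxa-Michael addition–elimination (6-endo-trig attack of the phenoxide on the methoxy-bearing carbon, then E1cB loss of methoxide) closes the pyranone whatever the enol ether geometry; acidifying the same solution cleaves both methoxymethyl acetals by acid-catalysed transacetalisation to methanol, while the benzyl ethers are inert.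

Step 10
Reactants: 17 3,4'-di-O-benzylkaempferol
Product: 18 sodium 3,4'-di-O-benzylkaempferol 7-sulfate
Conditions: SO3·pyridine (2 equiv), pyridine, rt; then aq NaHCO3; reversed-phase chromatography
Reagents that add atoms: sulfur trioxide–pyridine complex, [O-]S(=O)(=O)[n+]1ccccc1; sodium hydrogen carbonate, [Na+].OC([O-])=O
Why: O-Sulfonation of a phenol by a sulfur trioxide–amine complex; the 7-OH is the most acidic and the only unencumbered hydroxyl, whereas the 5-OH is locked in a hydrogen bond to the C4 carbonyl and in this class resists sulfation, acylation and alkylation under mild conditions; the basic work-up gives the stable sodium salt.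

Step 11
Reactants: 18 sodium 3,4'-di-O-benzylkaempferol 7-sulfate
Product: 20 kaempferol 7-O-sulfate, via sodium kaempferol 7-sulfate 19 (not isolated)
Conditions: H2 (1 atm), Pd/C, MeOH–THF, rt; filter; then 1 M HCl (1.0 equiv), 0 °C; C18 desalting, freeze-drying
Reagents that add atoms: none
Why: Hydrogenolysis of the two benzyl ethers over palladium metal on carbon, under which the aryl sulfate S–O bond and the pyranone double bond should not be reduced; the sulfate is kept as its salt until the last moment because the free acid hydrolyses autocatalytically, and one equivalent of acid in the cold then gives the hydrogen sulfate form.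

## Compound list

1 | phloroglucinol (benzene-1,3,5-triol) | Oc1cc(O)cc(O)c1 | starting material
2 | 3,5-bis(methoxymethoxy)phenol | COCOc1cc(O)cc(OCOC)c1 | intermediate
3 | 3,5-bis(methoxymethoxy)phenyl N-(propan-2-yl)carbamate | CC(C)NC(=O)Oc1cc(OCOC)cc(OCOC)c1 | intermediate
4 | 3,5-bis(methoxymethoxy)phenyl N-(tert-butyldimethylsilyl)-N-(propan-2-yl)carbamate | CC(C)N(C(=O)Oc1cc(OCOC)cc(OCOC)c1)[Si](C)(C)C(C)(C)C | intermediate
5 | 3,5-bis(methoxymethoxy)-2-(trimethylsilyl)phenyl N-(tert-butyldimethylsilyl)-N-(propan-2-yl)carbamate | CC(C)N(C(=O)Oc1cc(OCOC)cc(OCOC)c1[Si](C)(C)C)[Si](C)(C)C(C)(C)C | intermediate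
6 | 3,5-bis(methoxymethoxy)-2-(trimethylsilyl)phenyl N-(propan-2-yl)carbamate | CC(C)NC(=O)Oc1cc(OCOC)cc(OCOC)c1[Si](C)(C)C | intermediate
7 | 3,5-bis(methoxymethoxy)-2-(trimethylsilyl)phenol | COCOc1cc(O)c([Si](C)(C)C)c(OCOC)c1 | intermediate
8 | 3,5-bis(methoxymethoxy)-2-(trimethylsilyl)phenyl trifluoromethanesulfonate | COCOc1cc(OCOC)c([Si](C)(C)C)c(OS(=O)(=O)C(F)(F)F)c1 | intermediate
9 | ethyl 2-(benzyloxy)acetate | CCOC(=O)COCc1ccccc1 | starting material
10 | 4-(benzyloxy)benzoyl chloride | O=C(Cl)c1ccc(OCc2ccccc2)cc1 | starting material
11 | ethyl 2-(benzyloxy)-3-[4-(benzyloxy)phenyl]-3-oxopropanoate (racemic) | CCOC(=O)C(OCc1ccccc1)C(=O)c1ccc(OCc2ccccc2)cc1 | intermediate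
12 | ethyl (Z)-2-(benzyloxy)-3-[4-(benzyloxy)phenyl]-3-methoxyprop-2-enoate | CCOC(=O)/C(OCc1ccccc1)=C(/OC)c1ccc(OCc2ccccc2)cc1 | intermediate
13 | (Z)-2-(benzyloxy)-3-[4-(benzyloxy)phenyl]-3-methoxyprop-2-enoic acid | OC(=O)/C(OCc1ccccc1)=C(/OC)c1ccc(OCc2ccccc2)cc1 | intermediate
14 | 3,5-bis(methoxymethoxy)benzyne (1,2-didehydro-3,5-bis(methoxymethoxy)benzene) | COCOC1=CC(OCOC)=CC#C1 | intermediate
15 | (Z)-2-(benzyloxy)-3-[4-(benzyloxy)phenyl]-1-[2-hydroxy-4,6-bis(methoxymethoxy)phenyl]-3-methoxyprop-2-en-1-one | O=C(c1c(O)cc(OCOC)cc1OCOC)/C(OCc1ccccc1)=C(/OC)c1ccc(OCc2ccccc2)cc1 | intermediate
16 | 3-(benzyloxy)-2-[4-(benzyloxy)phenyl]-5,7-bis(methoxymethoxy)-4H-chromen-4-one | O=c1c(OCc2ccccc2)c(-c2ccc(OCc3ccccc3)cc2)oc2cc(OCOC)cc(OCOC)c12 | intermediate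
17 | 3-(benzyloxy)-2-[4-(benzyloxy)phenyl]-5,7-dihydroxy-4H-chromen-4-one (3,4'-di-O-benzylkaempferol) | O=c1c(OCc2ccccc2)c(-c2ccc(OCc3ccccc3)cc2)oc2cc(O)cc(O)c12 | intermediate
18 | sodium 3-(benzyloxy)-2-[4-(benzyloxy)phenyl]-5-hydroxy-4-oxo-4H-chromen-7-yl sulfate | O=c1c(OCc2ccccc2)c(-c2ccc(OCc3ccccc3)cc2)oc2cc(OS(=O)(=O)[O-])cc(O)c12.[Na+] | intermediate
19 | sodium 3,5-dihydroxy-2-(4-hydroxyphenyl)-4-oxo-4H-chromen-7-yl sulfate | O=c1c(O)c(-c2ccc(O)cc2)oc2cc(OS(=O)(=O)[O-])cc(O)c12.[Na+] | intermediate
20 | kaempferol 7-O-sulfate | O=c1c(O)c(-c2ccc(O)cc2)oc2cc(OS(=O)(=O)O)cc(O)c12 | target

## Step count and least certain steps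

Total step count: 11. Longest linear sequence: 8 steps (steps 1–4, then 8–11); the acid branch (steps 5–7) joins at step 8.

Step 8 (key step). What is most likely to go wrong is diversion of the aryne before C4–C4a is formed: protonation of the aryl anion ahead of acyl transfer (net O-arylation), [2+2] cycloaddition to the enol ether, or arylation of the product phenoxide by a second aryne. The cause is that acyl transfer through a strained four-membered transition state competes with these bimolecular traps. Fallback (aryllithium acylation), setting out from 1 and 13 and coming back at 17:
- Exhaustive etherification of 1 with methoxymethyl chloride would give 1,3,5-tris(methoxymethoxy)benzene F1, whose ring C–H bonds are all equivalent and each flanked by two acetals.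
- 13 would be coupled with N,O-dimethylhydroxylamine (carbodiimide) to (Z)-2-(benzyloxy)-3-[4-(benzyloxy)phenyl]-N,3-dimethoxy-N-methylprop-2-enamide F2.
- Lithiation of F1 (n-BuLi, TMEDA, THF, 0 °C) and addition to F2 at −78 °C would give (Z)-2-(benzyloxy)-3-[4-(benzyloxy)phenyl]-3-methoxy-1-[2,4,6-tris(methoxymethoxy)phenyl]prop-2-en-1-one F3.
- HCl in MeOH–THF would remove the three acetals and, with K2CO3 if needed, close ring C to give 17.

C4–C4a is then made by a symmetrical nucleophile with O1 already on the ring, so neither regiochemistry nor a proton quench arises, at the price of one more linear operation on the acid.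

Step 6. What is most likely to go wrong is methylation of the ambident enolate on carbon instead of oxygen, because the soft carbon terminus can compete even when it is fully substituted. A mixture of geometrical isomers would be harmless. Fallback (reversed polarity at C3), setting out from 11 and coming back at 13:
- Ph3PCl2 (from PPh3 and C2Cl6) with Et3N in MeCN would convert the enolised ketone into ethyl (Z)-2-(benzyloxy)-3-[4-(benzyloxy)phenyl]-3-chloroprop-2-enoate F4.
- NaOMe in MeOH would replace chloride by addition–elimination with concurrent transesterification, giving methyl (Z)-2-(benzyloxy)-3-[4-(benzyloxy)phenyl]-3-methoxyprop-2-enoate F5.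
- Aqueous LiOH added to the same flask, then careful acidification, would give 13.

The oxygen then enters as methoxide at an electrophilic carbon, so C-methylation cannot occur.

Step 3. What is most likely to go wrong is metalation at the carbon between the two acetals, or anionic migration or fragmentation of the carbamate before the silyl chloride is added, since three oxygen directors compete on one ring. Fallback (halogen–metal exchange in place of directed metalation), setting out from 2 and coming back at 7 and then 8:
- NBS with catalytic iPr2NH in CH2Cl2 at 0 °C would brominate ortho to the free hydroxyl, giving 2-bromo-3,5-bis(methoxymethoxy)phenol F6.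
- (Me3Si)2NH would give [2-bromo-3,5-bis(methoxymethoxy)phenoxy]trimethylsilane F7.
- n-BuLi in THF at −78 °C would effect bromine–lithium exchange and a retro-Brook 1,3 shift of silicon from oxygen to carbon, giving the lithium salt of 7.
- PhNTf2 would complete 8.

Step 11. What is most likely to go wrong is incomplete hydrogenolysis of the enolic 3-O-benzyl ether, partial reduction of C2=C3, or loss of the sulfate by acid-catalysed hydrolysis while the free acid is liberated and concentrated. Fallback (deprotection before sulfation), setting out from 17 and coming back at 19:
- Hydrogenolysis (H2, Pd/C) would give kaempferol F8.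
- One equivalent of SO3·pyridine in pyridine at 0 °C, relying on the acidity order 7-OH > 4'-OH > 3-OH > 5-OH, then NaHCO3 work-up and reversed-phase separation from minor isomers, would give 19, which is acidified as in step 11.

Should the acid form prove too labile to isolate, 19 would be the form kept and acidified immediately before use.

## Further compounds

F1 | step 8 | 1,3,5-tris(methoxymethoxy)benzene | COCOc1cc(OCOC)cc(OCOC)c1
F2 | step 8 | (Z)-2-(benzyloxy)-3-[4-(benzyloxy)phenyl]-N,3-dimethoxy-N-methylprop-2-enamide | CON(C)C(=O)/C(OCc1ccccc1)=C(/OC)c1ccc(OCc2ccccc2)cc1
F3 | step 8 | (Z)-2-(benzyloxy)-3-[4-(benzyloxy)phenyl]-3-methoxy-1-[2,4,6-tris(methoxymethoxy)phenyl]prop-2-en-1-one | O=C(c1c(OCOC)cc(OCOC)cc1OCOC)/C(OCc1ccccc1)=C(/OC)c1ccc(OCc2ccccc2)cc1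
F4 | step 6 | ethyl (Z)-2-(benzyloxy)-3-[4-(benzyloxy)phenyl]-3-chloroprop-2-enoate | CCOC(=O)/C(OCc1ccccc1)=C(/Cl)c1ccc(OCc2ccccc2)cc1
F5 | step 6 | methyl (Z)-2-(benzyloxy)-3-[4-(benzyloxy)phenyl]-3-methoxyprop-2-enoate | COC(=O)/C(OCc1ccccc1)=C(/OC)c1ccc(OCc2ccccc2)cc1
F6 | step 3 | 2-bromo-3,5-bis(methoxymethoxy)phenol | COCOc1cc(O)c(Br)c(OCOC)c1
F7 | step 3 | [2-bromo-3,5-bis(methoxymethoxy)phenoxy]trimethylsilane | COCOc1cc(O[Si](C)(C)C)c(Br)c(OCOC)c1
F8 | step 11 | kaempferol | O=c1c(O)c(-c2ccc(O)cc2)oc2cc(O)cc(O)c12
A1 | alternative 1 | 7-O-allyl-3,5,4'-tri-O-benzylkaempferol | O=c1c(OCc2ccccc2)c(-c2ccc(OCc3ccccc3)cc2)oc2cc(OCC=C)cc(OCc3ccccc3)c12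
A2 | alternative 1 | 1-[4-(allyloxy)-2-(benzyloxy)-6-bromophenyl]-2-(benzyloxy)-3-[4-(benzyloxy)phenyl]propane-1,3-dione | O=C(c1c(Br)cc(OCC=C)cc1OCc1ccccc1)C(OCc1ccccc1)C(=O)c1ccc(OCc2ccccc2)cc1
A3 | alternative 2 | 3,5,4'-tri-O-benzyl-7-O-(triisopropylsilyl)kaempferol | O=c1c(OCc2ccccc2)c(-c2ccc(OCc3ccccc3)cc2)oc2cc(O[Si](C(C)C)(C(C)C)C(C)C)cc(OCc3ccccc3)c12
A4 | alternative 2 | 2-(benzyloxy)-6-{[4-(benzyloxy)benzoyl]oxy}-4-[(triisopropylsilyl)oxy]benzoyl chloride | O=C(Cl)c1c(OCc2ccccc2)cc(O[Si](C(C)C)(C(C)C)C(C)C)cc1OC(=O)c1ccc(OCc2ccccc2)cc1
A5 | alternative 2 | (benzyloxymethylene)triphenylphosphorane | C(OCc1ccccc1)=P(c1ccccc1)(c1ccccc1)c1ccccc1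
A6 | alternative 3 | 3,4'-di-O-benzyl-7-O-(triisopropylsilyl)kaempferol | O=c1c(OCc2ccccc2)c(-c2ccc(OCc3ccccc3)cc2)oc2cc(O[Si](C(C)C)(C(C)C)C(C)C)cc(O)c12
A7 | alternative 3 | 5-(benzyloxy)-6-[4-(benzyloxy)phenyl]-2-(diazoacetyl)-4H-pyran-4-one | [N-]=[N+]=CC(=O)c1cc(=O)c(OCc2ccccc2)c(-c2ccc(OCc3ccccc3)cc2)o1
A8 | alternative 3 | (triisopropylsiloxy)acetylene | C#CO[Si](C(C)C)(C(C)C)C(C)C
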